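**Deceptive lag.** The pitfall lies in the early sample: Q at 95.5% after 0.500 d of the summer run looks like a slow reaction and invites a longer stay. Yet by 0.833 d Q stands at 31.8% and J at 67.1%, so J seems to speed its own making. The decision is whether the flask's charge and stay can stand, and when to sample it.

the same everywhere: X 15 mM (held)
- summer: Q 0.017 M (fed, over 6.0 h); run made earlier
- midnight: Q 0.066 M (fed, over 6.0 h); run made earlier
- flask: Q 0.033 M (fed, over 6.0 h); time 6.0 d

- summer (time / d: Q / %, J / %): 0.500: 95.5, 6.2; 0.833: 31.8, 67.1; 1.25: 0.2, 99.3; 2.00: 0.2, 100.7; 4.00: 1.3, 100.8; 6.00: 0.8, 100.6
- midnight (time / d: Q / %, J / %): 1.04: 0, 99.5; 2.08: 0.4, 99.7; 3.00: 0, 98.3; 4.00: 0.4, 99.0; 5.00: 0.9, 99.9; 6.00: 0, 101.2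

(each reading ± 1 percentage point)

- the numbers in the tables scatter with a standard deviation of 1 percentage point
- at the start none of X is in solution
- the reaction counts as stopped when no species that holds the Q changes by six tenths of a point or more over the second half of the time

* the state of affairs at 6.0 d: stopped, and by what, or still going (forward and back rates have come level / it is still moving / all of Q has reacted)
* conversion of Q at 6.0 d
* amount of J at 6.0 d, in percent of the Q charged
* amount of J if the flask were left three thousand times as long, in percent of the Q charged

**Frozen X.** X is held, so its level is frozen into one constant, and the loss of Q is written as K[Q][J], a pseudo-second-order autocatalysis. After the feed, ln([J]/[Q]) then climbs in a straight line. The first two summer readings that show both species give a climb of 10.5 d⁻¹, and dividing by the charge gives the reading 0.427 L mol⁻¹ min⁻¹. This climb constant, the rise of ln([J]/[Q]) per unit of time and of charge, goes to the next flask.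

**The decision.** In the flask the climb is 20.3 d⁻¹, and going from 100 times less J than Q to 100 times more takes 0.454 d. Tracing the summer ratio back to the end of its feed, and assuming that this seed ratio does not depend on the charge, puts the flask's crossing [J] = [Q] at 0.514 d. [Q] should stand 100 times below [J] by about 0.740 d, well before 6.0 d, so the charge stands and the samples belong near the crossing. Summer J drifts from 100.7% to 100.6%, less than the scatter of 1 percentage point, so J is reckoned to stay at the full charge. A reading of Q above the scatter at 6.0 d, or J sinking late, overturns this reckoning.

The forecast states that all of Q has reacted, with conversion 99.8%, J 99.8% and, long after, 99.8%, noting that “a higher charge shortens the lag rather than lengthening it”.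

**The result.** At 6.0 d the flask shows that all of Q has reacted, with conversion 100% and J 100%, and the answer for the much longer stay asked about is J 100%.

    Q + G → J (k = 5.40 × 10⁻⁴ L mol⁻¹ min⁻¹)
    X ⇌ G, rate k2*(csat - [G]) (kL = 0.320 min⁻¹)
    Q + G + J → 2 J (k = 29.0 L² mol⁻² min⁻¹)

**Two paths.** At 0.439 d the flask's Q is used 470 times faster by the path in which J takes part than by the path without J. At that moment the path without J has a half-life of 61 d for Q, long against 6.0 d. Half of the flask's conversion is reached at 0.489 d, against the crossing at 0.514 d reckoned with K. The neighbour charged with 0.013 M of Q climbs, by K, at 7.99 d⁻¹, which makes the same passage take 1.15 d, and it holds J at 100% at 6.00 d.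

The earlier runs and the new flask are calculated with constants of no real substance, noise included.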